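**Plan**

- Retrosynthesis: the side chain is cut at the ring A–carbinol bond and at the C–O bond between its C2 and the ring B oxygen. The oxolane is then cut at C3–CH3, at the ring bond O1–C2, at the ring B–alkyne bond and at C4–C5.
- Forward: C4–C5 is made by allenylstannane addition to veratraldehyde and ring B is attached by Sonogashira coupling. The five-membered ring then closes by iodocyclisation, C3 is methylated through its iodide and the enol ether is hydrogenated. The side chain is built last on the freed phenol (Mitsunobu, Weinreb ketone synthesis, reduction).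
- Enabling feature: in the oxolane (O1, C2 on ring B, C3 and C4 with methyls, C5 on veratryl ring C) the C5 oxygen sits four atoms from C2. The para oxygen of ring B makes C2 the cationic end of an iodine-activated aryl alkyne, so O1–C2 closes the ring and iodine marks C3 for the missing methyl.
- Stereochemistry: C4 comes from (S)-but-3-yn-2-ol by chirality transfer through an allene axis, and C5 from the syn-selective SE2′ addition. C2 and C3 are set by hydrogenation anti to the cis C4/C5 substituents. Side-chain C2 comes from ethyl (R)-lactate with Mitsunobu inversion, and side-chain C1 from chelation-controlled ketone reduction.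

Key step: step 6

Assumption: the stannylcuprate displacement is taken as anti SN2′ and the BF3-promoted addition as anti SE2′ with syn simple diastereoselection, as is usual for propargylic mesylates and allenylstannanes; on this basis (S)-but-3-yn-2-ol is the correct antipode.
Remark: all ring intermediates keep the oxolane numbering of the target (O1, C2 on ring B, C5 on ring C).

**Route**

Step 1
Reactants: 1 (S)-but-3-yn-2-ol
Product: 2 (S)-but-3-yn-2-yl methanesulfonate
Conditions: MsCl, Et3N, CH2Cl2, −78 to 0 °C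
Reagents that add atoms: methanesulfonyl chloride, CS(=O)(=O)Cl
Why: Mesylation of a secondary propargylic alcohol touches only the O–H bond, so the S configuration is kept and the leaving group for the SN2′ step is installed.

Step 2
Reactants: 2 (S)-but-3-yn-2-yl methanesulfonate
Product: 3 (Ra)-tributyl(buta-1,2-dien-1-yl)stannane
Conditions: Bu3SnH, LiN(iPr)2, THF, 0 °C; CuBr·SMe2, −78 °C; then 2, −78 °C
Reagents that add atoms: tributyltin hydride (deprotonated in the flask to Bu3SnLi), CCCC[SnH](CCCC)CCCC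
Why: Stannylcuprate SN2′ displacement of a propargylic mesylate should deliver tin to the alkyne terminus anti to the departing mesylate, converting the stereocentre of 2 into the R (M) allene axis.

Step 3
Reactants: 3 (Ra)-tributyl(buta-1,2-dien-1-yl)stannane; 4 veratraldehyde (3,4-dimethoxybenzaldehyde)
Product: 5 (1R,2S)-1-(3,4-dimethoxyphenyl)-2-methylbut-3-yn-1-ol
Conditions: BF3·OEt2, CH2Cl2, −78 °C; aq NaHCO3
Reagents that add atoms: none
Why: Lewis acid-promoted SE2′ propargylation of an aldehyde by an allenylstannane runs through an open transition state in which tin leaves anti to the incoming carbonyl carbon, so the allene axis should set C2 as S, and the arrangement that keeps the allenyl methyl away from the BF3-bound oxygen should give the syn adduct, hence C1 as R.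

Step 4
Reactants: 6 4-iodo-2-methoxyphenol
Product: 7 1-(benzyloxy)-4-iodo-2-methoxybenzene
Conditions: BnBr, K2CO3, DMF, rt
Reagents that add atoms: benzyl bromide, BrCc1ccccc1
Why: Williamson etherification of a phenoxide with a benzylic bromide masks the ring B phenol as a group that leaves later under hydrogenation.

Step 5
Reactants: 5 (1R,2S)-1-(3,4-dimethoxyphenyl)-2-methylbut-3-yn-1-ol; 7 1-(benzyloxy)-4-iodo-2-methoxybenzene
Product: 8 (1R,2S)-4-[4-(benzyloxy)-3-methoxyphenyl]-1-(3,4-dimethoxyphenyl)-2-methylbut-3-yn-1-ol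
Conditions: PdCl2(PPh3)2 (3 mol%), CuI (5 mol%), Et3N, THF, rt
Reagents that add atoms: none
Why: Sonogashira coupling of a terminal alkyne with an aryl iodide under zerovalent palladium and monovalent copper catalysis tolerates the free alcohol and should leave both stereocentres untouched.

Step 6
Reactants: 8 (1R,2S)-4-[4-(benzyloxy)-3-methoxyphenyl]-1-(3,4-dimethoxyphenyl)-2-methylbut-3-yn-1-ol
Product: 9 (4R,5R)-2-[4-(benzyloxy)-3-methoxyphenyl]-5-(3,4-dimethoxyphenyl)-3-iodo-4-methyl-4,5-dihydrofuran
Conditions: I2 (1.5 equiv), NaHCO3, MeCN, 0 °C; aq Na2S2O3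
Reagents that add atoms: iodine, II
Why: Iodine adds to the alkyne to give a bridged iodirenium ion whose positive charge sits mainly on C2, because the para-benzyloxy group of ring B stabilises a benzylic vinyl cation there; the C5 hydroxyl then attacks C2 anti to iodine and NaHCO3 takes up the proton, forming the O1–C2 and C3–I bonds. The closest known reaction type is the iodine-mediated cyclisation of 3-alkyn-1-ols to 3-iodo-4,5-dihydrofurans. The single ring closes in the 5-endo-dig mode, the 4-exo-dig alternative to an oxetane being strained and electronically mismatched. No stereocentre is created and C4 and C5 are not involved, so the syn alkynol should give the 4,5-cis ring (the descriptor at C4 changes to R only because iodine raises the priority of C3). The selectivity needed is regiochemical, oxygen to C2 and iodine to C3, and it is secured by the tether length together with the donor aryl group on C2.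

Step 7
Reactants: 9 (4R,5R)-2-[4-(benzyloxy)-3-methoxyphenyl]-5-(3,4-dimethoxyphenyl)-3-iodo-4-methyl-4,5-dihydrofuran
Product: 10 (4S,5R)-2-[4-(benzyloxy)-3-methoxyphenyl]-5-(3,4-dimethoxyphenyl)-3,4-dimethyl-4,5-dihydrofuran
Conditions: MeZnCl, Pd(PPh3)4 (5 mol%), THF, rt to 50 °C
Reagents that add atoms: methylzinc chloride, C[Zn]Cl
Why: Negishi coupling (oxidative addition of zerovalent palladium into the vinylic C3–I bond, transmetalation from zinc, reductive elimination) should place the missing methyl on C3 under neutral conditions that spare the acid-sensitive enol ether and the C4/C5 centres.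

Step 8
Reactants: 10 (4S,5R)-2-[4-(benzyloxy)-3-methoxyphenyl]-5-(3,4-dimethoxyphenyl)-3,4-dimethyl-4,5-dihydrofuran
Product: 12 4-[(2S,3R,4S,5R)-5-(3,4-dimethoxyphenyl)-3,4-dimethyloxolan-2-yl]-2-methoxyphenol, via debenzylated dihydrofuran phenol 11 (not isolated)
Conditions: H2 (1 atm), 10% Pd/C, NaHCO3, EtOAc, rt
Reagents that add atoms: none
Why: Heterogeneous catalytic hydrogenation should cleave the aryl benzyl ether first and then add H2 syn to the C2=C3 enol ether from the face opposite the cis C4 methyl and C5 aryl groups, which sets C2 (S) and C3 (R) and makes the oxolane all-cis, while NaHCO3 keeps the medium non-acidic to protect the benzylic ring C–O bonds.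

Step 9
Reactants: 12 4-[(2S,3R,4S,5R)-5-(3,4-dimethoxyphenyl)-3,4-dimethyloxolan-2-yl]-2-methoxyphenol; 13 ethyl (R)-lactate
Product: 14 ethyl (S)-2-{4-[(2S,3R,4S,5R)-5-(3,4-dimethoxyphenyl)-3,4-dimethyloxolan-2-yl]-2-methoxyphenoxy}propanoate
Conditions: PPh3, DIAD, THF, 0 °C to rt
Reagents that add atoms: none
Why: Mitsunobu etherification of a phenol with a secondary α-hydroxy ester proceeds by SN2 displacement of the alkoxyphosphonium ion, so the R lactate centre should be inverted to the S aryl ether that becomes C2 of the side chain.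

Step 10
Reactants: 14 ethyl (S)-2-{4-[(2S,3R,4S,5R)-5-(3,4-dimethoxyphenyl)-3,4-dimethyloxolan-2-yl]-2-methoxyphenoxy}propanoate
Product: 15 (S)-2-{4-[(2S,3R,4S,5R)-5-(3,4-dimethoxyphenyl)-3,4-dimethyloxolan-2-yl]-2-methoxyphenoxy}-N-methoxy-N-methylpropanamide
Conditions: MeNH(OMe)·HCl, iPrMgCl, THF, −20 to 0 °C
Reagents that add atoms: N,O-dimethylhydroxylamine hydrochloride, CNOC.Cl
Why: Weinreb amide formation by aminolysis of the ester with the chloromagnesium amide is fast at low temperature, where the α-aryloxy stereocentre should not enolise.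

Step 11
Reactants: 15 (S)-2-{4-[(2S,3R,4S,5R)-5-(3,4-dimethoxyphenyl)-3,4-dimethyloxolan-2-yl]-2-methoxyphenoxy}-N-methoxy-N-methylpropanamide; 16 3,4-dimethoxyphenylmagnesium bromide (commercial THF solution)
Product: 18 (S)-1-(3,4-dimethoxyphenyl)-2-{4-[(2S,3R,4S,5R)-5-(3,4-dimethoxyphenyl)-3,4-dimethyloxolan-2-yl]-2-methoxyphenoxy}propan-1-one, via magnesium-chelated tetrahedral adduct 17 (not isolated)
Conditions: THF, 0 °C; aq NH4Cl
Reagents that add atoms: none
Why: Weinreb ketone synthesis: the aryl Grignard adds once, the chelated adduct survives until work-up, and so neither over-addition nor base-induced epimerisation of a free α-aryloxy ketone should occur.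

Step 12
Reactants: 18 (S)-1-(3,4-dimethoxyphenyl)-2-{4-[(2S,3R,4S,5R)-5-(3,4-dimethoxyphenyl)-3,4-dimethyloxolan-2-yl]-2-methoxyphenoxy}propan-1-one
Product: 19 (1R,2S)-1-(3,4-dimethoxyphenyl)-2-{4-[(2S,3R,4S,5R)-5-(3,4-dimethoxyphenyl)-3,4-dimethyloxolan-2-yl]-2-methoxyphenoxy}propan-1-ol
Conditions: Zn(BH4)2, Et2O, −30 to 0 °C; aq NH4Cl
Reagents that add atoms: none
Why: Chelation-controlled hydride reduction (Cram chelate model): zinc bridges the carbonyl and aryl ether oxygens, hydride enters from the face of the α-hydrogen and not the α-methyl, and the S centre should thereby induce the R carbinol of the anti (erythro) alcohol.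

**Compound list**

1 | (S)-but-3-yn-2-ol | C#C[C@H](C)O | starting material
2 | (S)-but-3-yn-2-yl methanesulfonate | C#C[C@H](C)OS(C)(=O)=O | intermediate
3 | (Ra)-tributyl(buta-1,2-dien-1-yl)stannane, M helicity | [H]C(C)=[C@@]=C([H])[Sn](CCCC)(CCCC)CCCC | intermediate
4 | veratraldehyde (3,4-dimethoxybenzaldehyde) | COc1ccc(C=O)cc1OC | starting material
5 | (1R,2S)-1-(3,4-dimethoxyphenyl)-2-methylbut-3-yn-1-ol | O[C@@H](c1ccc(OC)c(OC)c1)[C@@H](C)C#C | intermediate
6 | 4-iodo-2-methoxyphenol | COc1cc(I)ccc1O | starting material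
7 | 1-(benzyloxy)-4-iodo-2-methoxybenzene | COc1cc(I)ccc1OCc1ccccc1 | intermediate
8 | (1R,2S)-4-[4-(benzyloxy)-3-methoxyphenyl]-1-(3,4-dimethoxyphenyl)-2-methylbut-3-yn-1-ol | O[C@@H](c1ccc(OC)c(OC)c1)[C@@H](C)C#Cc1ccc(OCc2ccccc2)c(OC)c1 | intermediate
9 | (4R,5R)-2-[4-(benzyloxy)-3-methoxyphenyl]-5-(3,4-dimethoxyphenyl)-3-iodo-4-methyl-4,5-dihydrofuran (4,5-cis) | COc1cc(C2O[C@@H](c3ccc(OC)c(OC)c3)[C@@H](C)C=2I)ccc1OCc1ccccc1 | intermediate
10 | (4S,5R)-2-[4-(benzyloxy)-3-methoxyphenyl]-5-(3,4-dimethoxyphenyl)-3,4-dimethyl-4,5-dihydrofuran | COc1cc(C2O[C@@H](c3ccc(OC)c(OC)c3)[C@@H](C)C=2C)ccc1OCc1ccccc1 | intermediate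
11 | 4-[(4S,5R)-5-(3,4-dimethoxyphenyl)-3,4-dimethyl-4,5-dihydrofuran-2-yl]-2-methoxyphenol (formed and consumed in step 8) | COc1cc(C2O[C@@H](c3ccc(OC)c(OC)c3)[C@@H](C)C=2C)ccc1O | intermediate
12 | 4-[(2S,3R,4S,5R)-5-(3,4-dimethoxyphenyl)-3,4-dimethyloxolan-2-yl]-2-methoxyphenol | COc1cc([C@H]2O[C@@H](c3ccc(OC)c(OC)c3)[C@@H](C)[C@H]2C)ccc1O | intermediate
13 | ethyl (R)-lactate | CCOC(=O)[C@@H](C)O | starting material
14 | ethyl (S)-2-{4-[(2S,3R,4S,5R)-5-(3,4-dimethoxyphenyl)-3,4-dimethyloxolan-2-yl]-2-methoxyphenoxy}propanoate | CCOC(=O)[C@H](C)Oc1ccc([C@H]2O[C@@H](c3ccc(OC)c(OC)c3)[C@@H](C)[C@H]2C)cc1OC | intermediate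
15 | (S)-2-{4-[(2S,3R,4S,5R)-5-(3,4-dimethoxyphenyl)-3,4-dimethyloxolan-2-yl]-2-methoxyphenoxy}-N-methoxy-N-methylpropanamide | CON(C)C(=O)[C@H](C)Oc1ccc([C@H]2O[C@@H](c3ccc(OC)c(OC)c3)[C@@H](C)[C@H]2C)cc1OC | intermediate
16 | 3,4-dimethoxyphenylmagnesium bromide | COc1ccc([Mg]Br)cc1OC | starting material
17 | bromomagnesium salt of the tetrahedral adduct of 15 and 16, unassigned at the new carbon (formed and consumed in step 11) | COc1ccc(C(O[Mg]Br)(N(C)OC)[C@H](C)Oc2ccc([C@H]3O[C@@H](c4ccc(OC)c(OC)c4)[C@@H](C)[C@H]3C)cc2OC)cc1OC | intermediate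
18 | (S)-1-(3,4-dimethoxyphenyl)-2-{4-[(2S,3R,4S,5R)-5-(3,4-dimethoxyphenyl)-3,4-dimethyloxolan-2-yl]-2-methoxyphenoxy}propan-1-one | COc1ccc(C(=O)[C@H](C)Oc2ccc([C@H]3O[C@@H](c4ccc(OC)c(OC)c4)[C@@H](C)[C@H]3C)cc2OC)cc1OC | intermediate
19 | (1R,2S)-1-(3,4-dimethoxyphenyl)-2-{4-[(2S,3R,4S,5R)-5-(3,4-dimethoxyphenyl)-3,4-dimethyloxolan-2-yl]-2-methoxyphenoxy}propan-1-ol | COc1ccc([C@@H](O)[C@H](C)Oc2ccc([C@H]3O[C@@H](c4ccc(OC)c(OC)c4)[C@@H](C)[C@H]3C)cc2OC)cc1OC | target

**Count and risks**

Total steps: 12. Longest linear sequence: 11 steps (steps 1–3 and 5–12); step 4 is a one-step side branch.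

Steps most likely to fail:

1. Step 8. Saturation of the tetrasubstituted enol ether is slow, so hydrogenolysis of the benzylic ring C–O bonds or palladium-mediated double-bond migration (which would erode C4) may compete. The fallback separates the two reductions and sets out from 10. The alkene is first saturated over 5% Rh/Al2O3 under H2 in EtOAc, a catalyst that hydrogenates enol ethers but has little tendency to cleave benzylic C–O bonds. With the same facial preference this should give (2S,3R,4S,5R)-2-[4-(benzyloxy)-3-methoxyphenyl]-5-(3,4-dimethoxyphenyl)-3,4-dimethyloxolane F1. A short, separate hydrogenolysis of the aryl benzyl ether (H2, 10% Pd/C, EtOAc, rt) on the saturated ring then returns to the route at 12.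

2. Step 3. The syn selectivity may be poor, or enantiomeric purity may be lost through racemisation of the allene axis or BF3-induced ionisation of the electron-rich benzylic alcohol. The fallback sets out from 4 and replaces the propargylation by an auxiliary-controlled aldol route.
   - Evans syn aldol reaction of 4 with (R)-4-benzyl-3-propionyloxazolidin-2-one (Bu2BOTf, iPr2NEt, CH2Cl2, −78 to 0 °C) should give (R)-4-benzyl-3-[(2R,3R)-3-(3,4-dimethoxyphenyl)-3-hydroxy-2-methylpropanoyl]oxazolidin-2-one F2.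
   - Silylation (TBSOTf, 2,6-lutidine) gives (R)-4-benzyl-3-[(2R,3R)-3-[(tert-butyldimethylsilyl)oxy]-3-(3,4-dimethoxyphenyl)-2-methylpropanoyl]oxazolidin-2-one F3.
   - Reductive removal of the auxiliary (LiBH4, MeOH, THF, 0 °C) gives (2S,3R)-3-[(tert-butyldimethylsilyl)oxy]-3-(3,4-dimethoxyphenyl)-2-methylpropan-1-ol F4.
   - Dess–Martin oxidation gives (2R,3R)-3-[(tert-butyldimethylsilyl)oxy]-3-(3,4-dimethoxyphenyl)-2-methylpropanal F5.
   - Ohira–Bestmann homologation (dimethyl (1-diazo-2-oxopropyl)phosphonate, K2CO3, MeOH) gives tert-butyl{[(1R,2S)-1-(3,4-dimethoxyphenyl)-2-methylbut-3-yn-1-yl]oxy}dimethylsilane F6.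
   - Desilylation with Bu4NF in THF returns to the route at 5.

3. Step 12. The aryl ether oxygen may chelate zinc only weakly, giving poor facial selectivity at the carbonyl. The fallback sets out from 18 and replaces substrate control by catalyst control: Corey–Bakshi–Shibata reduction with (R)-2-methyl-CBS-oxazaborolidine and BH3·SMe2 in THF at −20 °C. With ring A as the large substituent it should deliver hydride to the same carbonyl face and return directly to 19; it creates no new compound, F0.

**Further compounds**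

F1 | step 8 | (2S,3R,4S,5R)-2-[4-(benzyloxy)-3-methoxyphenyl]-5-(3,4-dimethoxyphenyl)-3,4-dimethyloxolane | COc1cc([C@H]2O[C@@H](c3ccc(OC)c(OC)c3)[C@@H](C)[C@H]2C)ccc1OCc1ccccc1
F2 | step 3 | (R)-4-benzyl-3-[(2R,3R)-3-(3,4-dimethoxyphenyl)-3-hydroxy-2-methylpropanoyl]oxazolidin-2-one | O[C@@H](c1ccc(OC)c(OC)c1)[C@@H](C)C(=O)N1C(=O)OC[C@H]1Cc1ccccc1
F3 | step 3 | (R)-4-benzyl-3-[(2R,3R)-3-[(tert-butyldimethylsilyl)oxy]-3-(3,4-dimethoxyphenyl)-2-methylpropanoyl]oxazolidin-2-one | CC(C)(C)[Si](C)(C)O[C@@H](c1ccc(OC)c(OC)c1)[C@@H](C)C(=O)N1C(=O)OC[C@H]1Cc1ccccc1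
F4 | step 3 | (2S,3R)-3-[(tert-butyldimethylsilyl)oxy]-3-(3,4-dimethoxyphenyl)-2-methylpropan-1-ol | CC(C)(C)[Si](C)(C)O[C@@H](c1ccc(OC)c(OC)c1)[C@@H](C)CO
F5 | step 3 | (2R,3R)-3-[(tert-butyldimethylsilyl)oxy]-3-(3,4-dimethoxyphenyl)-2-methylpropanal | CC(C)(C)[Si](C)(C)O[C@@H](c1ccc(OC)c(OC)c1)[C@@H](C)C=O
F6 | step 3 | tert-butyl{[(1R,2S)-1-(3,4-dimethoxyphenyl)-2-methylbut-3-yn-1-yl]oxy}dimethylsilane | CC(C)(C)[Si](C)(C)O[C@@H](c1ccc(OC)c(OC)c1)[C@@H](C)C#C
F0 | step 12 | none | none
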